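**Plan**
- Retrosynthesis: the C19–O ester bond and the C12–C13 bond to the butenolide are cut first; the C11=C12 vinyl group goes back to a C9 aldehyde, the C3 ketone to a protected carbinol and the C6 carbinol to a C6 enone.
- Ring B (C5–C10) carries cis methyls on C8 and C9, the one-carbon branch C11 on quaternary C9 and oxygen at C6 beside C5=C10. This is the imprint of a 2-silyloxydiene C10=C5–C6(OSi)=C7 on ring A plus (E)-2-methylbut-2-enal as C8=C9 (formyl carbon = C11), so C7–C8 and C9–C10 are cut together.
- The diene is cut at C5–C6 (Stille coupling) and ring A goes back to 2-methylcyclohexane-1,3-dione.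
- Forward order: ring A, then ring B by [4+2], then C12, the butenolide and the C19 ester; C3 is oxidised near the end.
- Stereochemistry: C4 (and a temporary C3 carbinol) from a CBS desymmetrisation; C8/C9 from the enal E geometry and an endo, α-face cycloaddition steered by C4; C6 from a second CBS reduction; C10 is transient.

Key step: step 8

Remark: halimane numbering is used (ring A = C1–C5 and C10, ring B = C5–C10, C11 on C9, C17 on C8, C18 and C19 on C4, C20 on C9). β is the face carrying C17, C19 and C20 in the target, α the opposite face (C18, C11, 6-OH), so the target is (4S,6S,8S,9R). Every bicyclic compound below has 4α-CH3, 4β-CH2O, 8β-CH3, 9β-CH3 and the C11 branch 9α.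
Abbreviations: TES = triethylsilyl, TBS = tert-butyldimethylsilyl.

**Step 1**
Reactants: 1 2-methylcyclohexane-1,3-dione
Product: 2 2-(hydroxymethyl)-2-methylcyclohexane-1,3-dione
Conditions: 37 % aq. HCHO, NaHCO3 (cat.), H2O, rt
Reagents that add atoms: formaldehyde, C=O
Why: Crossed aldol (Tollens-type hydroxymethylation) of the acidic C–H between the two carbonyls with formaldehyde; the carbon becomes quaternary, so only one hydroxymethyl group can enter.

**Step 2**
Reactants: 2 2-(hydroxymethyl)-2-methylcyclohexane-1,3-dione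
Product: 3 2-methyl-2-{[(triethylsilyl)oxy]methyl}cyclohexane-1,3-dione
Conditions: TESCl, imidazole, CH2Cl2, 0 °C
Reagents that add atoms: chlorotriethylsilane, CC[Si](Cl)(CC)CC
Why: Standard silylation of a primary alcohol with a silyl chloride and imidazole; the weak base avoids retro-aldol loss of formaldehyde, and the bulky CH2OTES arm later differentiates the two faces of ring A.

**Step 3**
Reactants: 3 2-methyl-2-{[(triethylsilyl)oxy]methyl}cyclohexane-1,3-dione
Product: 4 (2S,3S)-3-hydroxy-2-methyl-2-{[(triethylsilyl)oxy]methyl}cyclohexan-1-one (hydroxyl cis to the CH2OTES group)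
Conditions: (R)-2-methyl-CBS-oxazaborolidine (C18H20BNO, 20 mol %), catecholborane (1.1 equiv), toluene/CH2Cl2, −78 → −40 °C
Reagents that add atoms: none
Why: Corey–Bakshi–Shibata reduction used to desymmetrise a prochiral 2,2-disubstituted 1,3-dione: the (R)-catalyst delivers hydride to the Re face of a carbonyl whose large group is the quaternary carbon, and only one of the two enantiotopic carbonyls offers that face on the side of the small methyl group (anti to CH2OTES), so the carbinol (S) and the quaternary centre (S, the future C4) are set together, and one hydride equivalent stops at the hydroxy ketone.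

**Step 4**
Reactants: 4 (2S,3S)-3-hydroxy-2-methyl-2-{[(triethylsilyl)oxy]methyl}cyclohexan-1-one
Product: 5 (2S,3S)-2-methyl-3-[(triethylsilyl)oxy]-2-{[(triethylsilyl)oxy]methyl}cyclohexan-1-one
Conditions: TESOTf, 2,6-lutidine, CH2Cl2, −78 °C
Reagents that add atoms: triethylsilyl trifluoromethanesulfonate, CC[Si](CC)(CC)OS(=O)(=O)C(F)(F)F
Why: Silylation of a hindered secondary alcohol with a silyl triflate and a non-nucleophilic base, mild enough to avoid retro-aldol opening of the β-hydroxy ketone.

**Step 5**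
Reactants: 5 (2S,3S)-2-methyl-3-[(triethylsilyl)oxy]-2-{[(triethylsilyl)oxy]methyl}cyclohexan-1-one
Product: 7 (5S,6S)-6-methyl-5-[(triethylsilyl)oxy]-6-{[(triethylsilyl)oxy]methyl}cyclohex-1-en-1-yl trifluoromethanesulfonate, via potassium enolate 6 (not isolated)
Conditions: KN(SiMe3)2, THF, −78 °C; then PhNTf2, −78 → 0 °C
Reagents that add atoms: N-phenylbis(trifluoromethanesulfonimide), O=S(=O)(N(c1ccccc1)S(=O)(=O)C(F)(F)F)C(F)(F)F
Why: Enol triflate formation by kinetic deprotonation and O-sulfonylation; the ketone (C5) can enolise only toward C10 because C4 is quaternary, so a single regioisomer forms.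

**Step 6**
Reactants: 7 (5S,6S)-6-methyl-5-[(triethylsilyl)oxy]-6-{[(triethylsilyl)oxy]methyl}cyclohex-1-en-1-yl trifluoromethanesulfonate; 8 tributyl(1-ethoxyethenyl)stannane
Product: 10 1-[(5S,6S)-6-methyl-5-[(triethylsilyl)oxy]-6-{[(triethylsilyl)oxy]methyl}cyclohex-1-en-1-yl]ethan-1-one, via 2-ethoxydiene 9 (not isolated)
Conditions: Pd(PPh3)4 (5 mol %), CuI (10 mol %), LiCl (3 equiv), THF, 65 °C; then 0.5 M aq. oxalic acid, THF, 0 °C
Reagents that add atoms: water, O
Why: Stille coupling of an enol triflate with an α-alkoxyvinylstannane (LiCl and CuI assist transmetalation at the hindered carbon) forms C5–C6, and the very acid-labile dienyl ethyl ether is then hydrolysed to the methyl ketone under conditions that leave the TES ethers intact.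

**Step 7**
Reactants: 10 1-[(5S,6S)-6-methyl-5-[(triethylsilyl)oxy]-6-{[(triethylsilyl)oxy]methyl}cyclohex-1-en-1-yl]ethan-1-one
Product: 11 ring A silyloxydiene (5S,6S)-1-{1-[(tert-butyldimethylsilyl)oxy]ethenyl}-6-methyl-5-[(triethylsilyl)oxy]-6-{[(triethylsilyl)oxy]methyl}cyclohex-1-ene
Conditions: TBSOTf, Et3N, CH2Cl2, −78 → 0 °C
Reagents that add atoms: tert-butyldimethylsilyl trifluoromethanesulfonate, CC(C)(C)[Si](C)(C)OS(=O)(=O)C(F)(F)F
Why: Soft enolisation of a methyl enone (silyl triflate plus amine base) removes a methyl proton and gives the cross-conjugated 2-silyloxydiene C10=C5–C6(OTBS)=C7.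

**Step 8**
Reactants: 11 ring A silyloxydiene; 12 (E)-2-methylbut-2-enal (tiglic aldehyde)
Product: 13 cycloadduct 6-(TBS-oxy)-3β,19-bis(TES-oxy)-12,13,14,15,16-pentanorhalim-5-en-11-al with 10β-H
Conditions: 12 (2 equiv), Me2AlCl (1.2 equiv), CH2Cl2, −78 → −40 °C; then aq. work-up
Reagents that add atoms: none
Why: Me2AlCl binds the formyl oxygen of 12 and lowers its LUMO, and 11 adds in a concerted but asynchronous normal-demand [4+2] cycloaddition in which the nucleophilic enol-ether terminus C7 leads onto the enal β-carbon C8 while C10 closes onto the α-carbon C9; the closest known reaction type is the Lewis-acid-promoted Diels–Alder reaction of 1-(1-silyloxyvinyl)cyclohexenes with α-substituted enals, which forms quaternary carbons. Ring B (C5–C10) closes as a six-membered carbocycle by suprafacial addition on both partners and emerges as the C5=C6 silyl enol ether with the silyloxy carbon para to the formyl-bearing C9. At C8 and C9 the E geometry of 12 is transferred, so the two methyls are cis, and their sense relative to C4 follows from an endo-formyl transition state on the α-face of the diene, which also gives 10β-H. The α-face is needed and should be favoured because the equatorial C3 silyloxy group and the allylic strain between the C6 silyloxy group and the C4 substituents place the CH2OTES arm pseudoaxial on the β-face, where it blocks approach. The endo mode is needed and should be favoured because the complexed formyl group is the only substituent with secondary overlap, while the exo positions keep both methyls clear of the C4 and C6 substituents. Me2AlCl also scavenges adventitious acid, so the diene and the product enol ether survive.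

**Step 9**
Reactants: 13 cycloadduct aldehyde
Product: 14 6-(TBS-oxy)-3β,19-bis(TES-oxy)-13,14,15,16-tetranorhalima-5,11-diene with 10β-H
Conditions: Ph3PCH3Br, KOtBu, THF, 0 °C → rt
Reagents that add atoms: methyltriphenylphosphonium bromide, C[P+](c1ccccc1)(c1ccccc1)c1ccccc1.[Br-]
Why: Wittig methylenation of a non-enolisable neopentyl aldehyde; C9 cannot epimerise and the ylide leaves the silyl ethers and the silyl enol ether untouched.

**Step 10**
Reactants: 14 silyl enol ether diene
Product: 15 3β,19-bis(TES-oxy)-13,14,15,16-tetranorhalima-5(10),11-dien-6-one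
Conditions: Pd(OAc)2 (1.2 equiv), MeCN, rt → 40 °C
Reagents that add atoms: none
Why: Saegusa–Ito oxidation: the silyl enol ether gives a C5 palladium enolate, and syn β-hydride elimination can only use H10 because C4 is quaternary, so the C5=C10 enone forms regiospecifically and the C10 stereocentre is erased; the vinyl group has no allylic hydrogen and should be left alone.

**Step 11**
Reactants: 15 enone
Product: 16 3β,19-bis(TES-oxy)-13,14,15,16-tetranorhalima-5(10),11-dien-6α-ol (6S)
Conditions: (R)-2-methyl-CBS-oxazaborolidine (C18H20BNO, 30 mol %), catecholborane (1.5 equiv), toluene, −78 → −30 °C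
Reagents that add atoms: none
Why: Corey–Bakshi–Shibata reduction of an enone: with the tetrasubstituted alkenyl carbon C5 as the large group, the (R)-catalyst delivers hydride to the Re (β) face of C6=O and sets the 6α (S) carbinol under reagent control; catecholborane at low temperature does not hydroborate the vinyl group.

**Step 12**
Reactants: 16 allylic alcohol
Product: 17 6α-(TBS-oxy)-3β,19-bis(TES-oxy)-13,14,15,16-tetranorhalima-5(10),11-diene
Conditions: TBSOTf, 2,6-lutidine, CH2Cl2, −78 → 0 °C
Reagents that add atoms: tert-butyldimethylsilyl trifluoromethanesulfonate, CC(C)(C)[Si](C)(C)OS(=O)(=O)C(F)(F)F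
Why: Silyl triflate silylation of a hindered secondary alcohol; it gives a C6 ether that is far more acid-stable than the two TES ethers, which is the basis of step 14.

**Step 13**
Reactants: 17 vinyl compound; 18 4-bromofuran-2(5H)-one
Product: 20 6α-(TBS-oxy)-3β,19-bis(TES-oxy)halima-5(10),13-dien-15,16-olide, via B-alkyl-9-BBN adduct 19 (not isolated)
Conditions: 9-BBN-H, THF, 0 → 50 °C; then 18, PdCl2(dppf) (5 mol %), AsPh3 (10 mol %), 3 M aq. K3PO4, DMF, rt
Reagents that add atoms: none
Why: Anti-Markovnikov hydroboration with 9-BBN touches only the monosubstituted alkene (the tetrasubstituted C5=C10 bond is inert), and B-alkyl Suzuki–Miyaura coupling of the primary alkylborane with the β-bromobutenolide forms C12–C13 under phosphate base at room temperature, which the butenolide tolerates.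

**Step 14**
Reactants: 20 butenolide
Product: 21 6α-(TBS-oxy)-3β,19-dihydroxyhalima-5(10),13-dien-15,16-olide
Conditions: pyridinium p-toluenesulfonate (20 mol %), MeOH/CH2Cl2, 0 °C → rt
Reagents that add atoms: none
Why: Acid-catalysed methanolysis of silyl ethers: TES ethers cleave roughly two orders of magnitude faster than a TBS ether, so both ring A hydroxyls are freed while the C6 ether stays.

**Step 15**
Reactants: 22 3-(4-hydroxyphenyl)propanoic acid
Product: 24 3-{4-[(tert-butyldimethylsilyl)oxy]phenyl}propanoic acid, via bis-silyl derivative 23 (not isolated)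
Conditions: TBSCl (2.2 equiv), imidazole, DMF, rt; then AcOH/THF/H2O, rt
Reagents that add atoms: tert-butyldimethylsilyl chloride, CC(C)(C)[Si](C)(C)Cl
Why: Silylation of both the phenol and the acid, then selective hydrolysis of the much more labile silyl ester, leaves the phenol masked so that it cannot compete in the esterification.

**Step 16**
Reactants: 21 diol; 24 3-{4-[(tert-butyldimethylsilyl)oxy]phenyl}propanoic acid
Product: 25 6α-(TBS-oxy)-3β-hydroxy-15,16-olide 19-ester of 24
Conditions: 24 (1.05 equiv), DCC (1.1 equiv), 4-(dimethylamino)pyridine (10 mol %), CH2Cl2, 0 °C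
Reagents that add atoms: none
Why: Steglich esterification; the primary C19 hydroxyl should be acylated in preference to the secondary C3 hydroxyl, which sits next to the quaternary centre.

**Step 17**
Reactants: 25 hydroxy ester
Product: 26 6α-(TBS-oxy)-3-oxo-15,16-olide 19-ester (bis-TBS-protected target)
Conditions: Dess–Martin periodinane, CH2Cl2, 0 °C → rt
Reagents that add atoms: none
Why: Dess–Martin oxidation of the only free secondary alcohol under near-neutral conditions; the resulting β-acyloxy ketone has no hydrogen on C4 and cannot eliminate.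

**Step 18**
Reactants: 26 bis-TBS-protected target
Product: 27 CNP0301014.1, (4S,6S,8S,9R)-6α-hydroxy-3-oxohalima-5(10),13-dien-15,16-olid-19-yl 3-(4-hydroxyphenyl)propanoate
Conditions: HF·pyridine, pyridine, THF, 0 °C → rt
Reagents that add atoms: none
Why: Fluoride-mediated desilylation in a pyridine-buffered medium removes the allylic and the aryl silyl ethers without ester cleavage, acyl migration or ionisation of the allylic alcohol.

**Compound list**
1 | 2-methylcyclohexane-1,3-dione | CC1C(=O)CCCC1=O | starting material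
2 | 2-(hydroxymethyl)-2-methylcyclohexane-1,3-dione | CC1(CO)C(=O)CCCC1=O | intermediate
3 | 2-methyl-2-{[(triethylsilyl)oxy]methyl}cyclohexane-1,3-dione | CC1(CO[Si](CC)(CC)CC)C(=O)CCCC1=O | intermediate
4 | (2S,3S)-3-hydroxy-2-methyl-2-{[(triethylsilyl)oxy]methyl}cyclohexan-1-one | O=C1CCC[C@H](O)[C@]1(C)CO[Si](CC)(CC)CC | intermediate
5 | (2S,3S)-2-methyl-3-[(triethylsilyl)oxy]-2-{[(triethylsilyl)oxy]methyl}cyclohexan-1-one | O=C1CCC[C@H](O[Si](CC)(CC)CC)[C@]1(C)CO[Si](CC)(CC)CC | intermediate
6 | potassium (5S,6S)-6-methyl-5-[(triethylsilyl)oxy]-6-{[(triethylsilyl)oxy]methyl}cyclohex-1-en-1-olate | [K+].[O-]C1=CCC[C@H](O[Si](CC)(CC)CC)[C@]1(C)CO[Si](CC)(CC)CC | intermediate (not isolated)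
7 | (5S,6S)-6-methyl-5-[(triethylsilyl)oxy]-6-{[(triethylsilyl)oxy]methyl}cyclohex-1-en-1-yl trifluoromethanesulfonate | O=S(=O)(OC1=CCC[C@H](O[Si](CC)(CC)CC)[C@]1(C)CO[Si](CC)(CC)CC)C(F)(F)F | intermediate
8 | tributyl(1-ethoxyethenyl)stannane | CCOC(=C)[Sn](CCCC)(CCCC)CCCC | starting material
9 | (5S,6S)-1-(1-ethoxyethenyl)-6-methyl-5-[(triethylsilyl)oxy]-6-{[(triethylsilyl)oxy]methyl}cyclohex-1-ene | C=C(OCC)C1=CCC[C@H](O[Si](CC)(CC)CC)[C@]1(C)CO[Si](CC)(CC)CC | intermediate (not isolated)
10 | 1-[(5S,6S)-6-methyl-5-[(triethylsilyl)oxy]-6-{[(triethylsilyl)oxy]methyl}cyclohex-1-en-1-yl]ethan-1-one | CC(=O)C1=CCC[C@H](O[Si](CC)(CC)CC)[C@]1(C)CO[Si](CC)(CC)CC | intermediate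
11 | (5S,6S)-1-{1-[(tert-butyldimethylsilyl)oxy]ethenyl}-6-methyl-5-[(triethylsilyl)oxy]-6-{[(triethylsilyl)oxy]methyl}cyclohex-1-ene (ring A silyloxydiene) | C=C(O[Si](C)(C)C(C)(C)C)C1=CCC[C@H](O[Si](CC)(CC)CC)[C@]1(C)CO[Si](CC)(CC)CC | intermediate
12 | (E)-2-methylbut-2-enal (tiglic aldehyde) | C/C=C(\C)C=O | starting material
13 | 6-(TBS-oxy)-3β,19-bis(TES-oxy)-12,13,14,15,16-pentanorhalim-5-en-11-al, 10β-H (cycloadduct) | C[C@H]1CC(O[Si](C)(C)C(C)(C)C)=C2[C@H](CC[C@H](O[Si](CC)(CC)CC)[C@]2(C)CO[Si](CC)(CC)CC)[C@]1(C)C=O | intermediate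
14 | 6-(TBS-oxy)-3β,19-bis(TES-oxy)-13,14,15,16-tetranorhalima-5,11-diene, 10β-H | C[C@H]1CC(O[Si](C)(C)C(C)(C)C)=C2[C@H](CC[C@H](O[Si](CC)(CC)CC)[C@]2(C)CO[Si](CC)(CC)CC)[C@]1(C)C=C | intermediate
15 | 3β,19-bis(TES-oxy)-13,14,15,16-tetranorhalima-5(10),11-dien-6-one | C[C@H]1CC(=O)C2=C(CC[C@H](O[Si](CC)(CC)CC)[C@]2(C)CO[Si](CC)(CC)CC)[C@]1(C)C=C | intermediate
16 | 3β,19-bis(TES-oxy)-13,14,15,16-tetranorhalima-5(10),11-dien-6α-ol | C[C@H]1C[C@H](O)C2=C(CC[C@H](O[Si](CC)(CC)CC)[C@]2(C)CO[Si](CC)(CC)CC)[C@]1(C)C=C | intermediate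
17 | 6α-(TBS-oxy)-3β,19-bis(TES-oxy)-13,14,15,16-tetranorhalima-5(10),11-diene | C[C@H]1C[C@H](O[Si](C)(C)C(C)(C)C)C2=C(CC[C@H](O[Si](CC)(CC)CC)[C@]2(C)CO[Si](CC)(CC)CC)[C@]1(C)C=C | intermediate
18 | 4-bromofuran-2(5H)-one | BrC1=CC(=O)OC1 | starting material
19 | 12-(9-borabicyclo[3.3.1]nonan-9-yl)-6α-(TBS-oxy)-3β,19-bis(TES-oxy)-13,14,15,16-tetranorhalim-5(10)-ene | C[C@H]1C[C@H](O[Si](C)(C)C(C)(C)C)C2=C(CC[C@H](O[Si](CC)(CC)CC)[C@]2(C)CO[Si](CC)(CC)CC)[C@]1(C)CCB1C2CCCC1CCC2 | intermediate (not isolated)
20 | 6α-(TBS-oxy)-3β,19-bis(TES-oxy)halima-5(10),13-dien-15,16-olide | C[C@H]1C[C@H](O[Si](C)(C)C(C)(C)C)C2=C(CC[C@H](O[Si](CC)(CC)CC)[C@]2(C)CO[Si](CC)(CC)CC)[C@]1(C)CCC1=CC(=O)OC1 | intermediate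
21 | 6α-(TBS-oxy)-3β,19-dihydroxyhalima-5(10),13-dien-15,16-olide | C[C@H]1C[C@H](O[Si](C)(C)C(C)(C)C)C2=C(CC[C@H](O)[C@]2(C)CO)[C@]1(C)CCC1=CC(=O)OC1 | intermediate
22 | 3-(4-hydroxyphenyl)propanoic acid | OC(=O)CCc1ccc(O)cc1 | starting material
23 | tert-butyldimethylsilyl 3-{4-[(tert-butyldimethylsilyl)oxy]phenyl}propanoate | CC(C)(C)[Si](C)(C)OC(=O)CCc1ccc(O[Si](C)(C)C(C)(C)C)cc1 | intermediate (not isolated)
24 | 3-{4-[(tert-butyldimethylsilyl)oxy]phenyl}propanoic acid | OC(=O)CCc1ccc(O[Si](C)(C)C(C)(C)C)cc1 | intermediate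
25 | 6α-(TBS-oxy)-3β-hydroxyhalima-5(10),13-dien-15,16-olid-19-yl 3-{4-[(tert-butyldimethylsilyl)oxy]phenyl}propanoate | C[C@H]1C[C@H](O[Si](C)(C)C(C)(C)C)C2=C(CC[C@H](O)[C@]2(C)COC(=O)CCc2ccc(O[Si](C)(C)C(C)(C)C)cc2)[C@]1(C)CCC1=CC(=O)OC1 | intermediate
26 | 6α-(TBS-oxy)-3-oxohalima-5(10),13-dien-15,16-olid-19-yl 3-{4-[(tert-butyldimethylsilyl)oxy]phenyl}propanoate | C[C@H]1C[C@H](O[Si](C)(C)C(C)(C)C)C2=C(CCC(=O)[C@]2(C)COC(=O)CCc2ccc(O[Si](C)(C)C(C)(C)C)cc2)[C@]1(C)CCC1=CC(=O)OC1 | intermediate
27 | CNP0301014.1, (4S,6S,8S,9R)-6α-hydroxy-3-oxohalima-5(10),13-dien-15,16-olid-19-yl 3-(4-hydroxyphenyl)propanoate | C[C@H]1C[C@H](O)C2=C(CCC(=O)[C@]2(C)COC(=O)CCc2ccc(O)cc2)[C@]1(C)CCC1=CC(=O)OC1 | target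

**Step count**
Total: 18 steps. Longest linear sequence: 17 steps (steps 1–14 and 16–18, from 1); step 15 is a one-step side branch.

**Steps most likely to fail**

Step 8. The sense at C8/C9 relative to C4 depends on two selections at once, diene face and endo/exo mode, and the hindered diene may discriminate poorly between the methyl and CH2OTES faces or react slowly enough to be lost by protodesilylation. The fallback sets out from 11 and 12 and comes back at 13 (and, for an epimer, at 15). It moves stereocontrol from the diene to the dienophile. The cycloaddition is run with a chiral oxazaborolidinium Lewis acid: the N-protonated B-(2-methylphenyl)oxazaborolidine from α,α-diphenylprolinol as its triflimide salt, [C24H25BNO]+[N(SO2CF3)2]−, in CH2Cl2 at −78 °C. Such ions hold an α-substituted enal through boron and a formyl C–H···O contact and expose one enal face. The antipode that leaves the C9 Si/C8 Re face open (expected: the ion from (R)-α,α-diphenylprolinol) should fix C8 and C9 directly, whichever diene face or endo/exo mode operates. The product should then be 13 together with, at most, its 10α-H epimer F1, which has the same C8/C9 configuration. F1 is methylenated like 13 to the 10α-H silyl enol ether diene F2, and both converge on 15 in the Saegusa–Ito step, where C10 becomes trigonal.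

Step 11. Reduction of the hindered C6 carbonyl may be sluggish, or substrate bias (an axial C17 methyl on the β-face) may override the catalyst so that hydride arrives from the α-face. The fallback sets out from 15 and comes back at 16. It accepts substrate control: Luche reduction (NaBH4, CeCl3·7H2O, MeOH, −78 °C) should give the 6β-alcohol F3. Mitsunobu inversion (4-nitrobenzoic acid, PPh3, diisopropyl azodicarboxylate, toluene) then gives the 6α 4-nitrobenzoate F4, and methanolysis (K2CO3, MeOH) releases 16.

Step 10. The palladium enolate must form at the most congested carbon (C5, next to quaternary C4) and reach syn alignment with H10 on the face flanked by the axial C19 arm; failure would show as simple hydrolysis to the saturated ketone. The fallback sets out from 14 and comes back at 15. It replaces dehydrogenation by halogenation–dehydrohalogenation. N-Bromosuccinimide (THF, −78 °C) should brominate the silyl enol ether regiospecifically at C5 from the open α-face to give the 5α-bromo-6-ketone F5. Li2CO3/LiBr in DMF at 110 °C then removes HBr anti-periplanar across C5–C10 (C4 has no hydrogen) to give 15.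

**Further compounds**
F1 | step 8 | 10α-H epimer of cycloadduct 13 | C[C@H]1CC(O[Si](C)(C)C(C)(C)C)=C2[C@@H](CC[C@H](O[Si](CC)(CC)CC)[C@]2(C)CO[Si](CC)(CC)CC)[C@]1(C)C=O
F2 | step 8 | 10α-H epimer of silyl enol ether diene 14 | C[C@H]1CC(O[Si](C)(C)C(C)(C)C)=C2[C@@H](CC[C@H](O[Si](CC)(CC)CC)[C@]2(C)CO[Si](CC)(CC)CC)[C@]1(C)C=C
F3 | step 11 | 6β-alcohol (C6 epimer of 16) | C[C@H]1C[C@@H](O)C2=C(CC[C@H](O[Si](CC)(CC)CC)[C@]2(C)CO[Si](CC)(CC)CC)[C@]1(C)C=C
F4 | step 11 | 6α 4-nitrobenzoate of 16 | C[C@H]1C[C@H](OC(=O)c3ccc(cc3)[N+](=O)[O-])C2=C(CC[C@H](O[Si](CC)(CC)CC)[C@]2(C)CO[Si](CC)(CC)CC)[C@]1(C)C=C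
F5 | step 10 | 5α-bromo-3β,19-bis(TES-oxy)-13,14,15,16-tetranorhalim-11-en-6-one, 10β-H | C[C@H]1CC(=O)[C@]2(Br)[C@H](CC[C@H](O[Si](CC)(CC)CC)[C@]2(C)CO[Si](CC)(CC)CC)[C@]1(C)C=C
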